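## Retrosynthetic overview

1. Last bonds: acid closes the 12,6-lactone from O6 onto a tert-butyl 2-substituted acrylate, after O8 has been acylated with the (S)-hydroxy acid (made from (R)-lactic acid).
2. Key disconnection: C11–C7 and O–C6 are made together by thermal isomerisation of an O8-bound malonyl alkoxyamine (5-exo radical closure, then nitroxide capture at C6). The tether carbonyl later leaves as CO2 while C13 enters; the captured oxygen becomes the lactone oxygen.
3. Enabling feature: on the oxepane ring O–C5–C6–C7–C8–C9–C10, O8 and C11 are cis (on the face that carries the C1–C4 bridge) and the C6 oxygen is trans to both. An O8 tether can therefore only deliver C11 to the correct face of C7, and C6, flanked by C4 (on C5) and C11 (on C7), stays open only on the other face.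
4. Core: the C5–O–C10 ether comes from iridium-catalysed allylic etherification of a tertiary alcohol (C10 set by Sharpless epoxidation of geraniol); two ring-closing metatheses then give the 11-oxabicyclo[4.4.1]undecadiene.
5. Ring order: oxepane ring (C6=C7), oxepine ring (C3=C4), temporary γ-lactone on C7–C8 (key step), final 12,6-lactone.

Key step: step 17

Remarks on the chemistry:
- Germacrane numbering is used for the core (ring C1–C10, lactone C11–C13, C14 methyl on C10, C15 ester carbon on C4). "Face X" of the oxepane ring is the face carrying C4 and C1; "face Y" is the other.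
- C8 is carried as both epimers from step 4 to step 11, erased in step 12 and set in step 14.
- The side-chain acid is assumed not to be purchasable as a single enantiomer.

## Route

Step 1
Reactants: 1 geraniol
Product: 2 (2S,3S)-2,3-epoxygeraniol
Conditions: Ti(OiPr)4 (cat.), L-(+)-diethyl tartrate (cat.), t-BuOOH, 4 Å MS, CH2Cl2, −20 °C
Reagents that add atoms: tert-butyl hydroperoxide, CC(C)(C)OO
Why: Sharpless asymmetric epoxidation of the allylic alcohol, in which the L-tartrate catalyst delivers oxygen to the face giving the (2S,3S)-epoxide and so fixes the future C10–O centre.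

Step 2
Reactants: 2 (2S,3S)-2,3-epoxygeraniol
Product: 3 (3S)-3,7-dimethyloct-6-ene-1,3-diol
Conditions: NaAlH2(OCH2CH2OMe)2, THF, 0 °C
Reagents that add atoms: none
Why: Alkoxide-directed hydride opening of a 2,3-epoxy alcohol at C2 should give the 1,3-diol, the tertiary C–O bond (future C10) not being touched.

Step 3
Reactants: 3 (3S)-3,7-dimethyloct-6-ene-1,3-diol
Product: 4 (3S)-3-hydroxy-3,7-dimethyloct-6-enal
Conditions: TEMPO (cat.), PhI(OAc)2, CH2Cl2, rt; used crude
Reagents that add atoms: none
Why: Nitroxide-catalysed oxidation is selective for the primary alcohol and cannot oxidise the tertiary one.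

Step 4
Reactants: 4 (3S)-3-hydroxy-3,7-dimethyloct-6-enal
Product: 5 (5S)-5,9-dimethyldeca-1,8-diene-3,5-diol (both C3 epimers)
Conditions: CH2=CHMgBr, CeCl3, THF, −78 °C
Reagents that add atoms: vinylmagnesium bromide, C=C[Mg]Br
Why: Carbonyl addition of the cerium-modified Grignard reagent (which suppresses retro-aldol cleavage) gives the allylic alcohol; no control at the new carbinol (C8) is needed because it is erased in step 12.

Step 5
Reactants: 5 (5S)-5,9-dimethyldeca-1,8-diene-3,5-diol
Product: 6 (5S)-3-[(tert-butyldimethylsilyl)oxy]-5,9-dimethyldeca-1,8-dien-5-ol (both C3 epimers)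
Conditions: TBSCl, imidazole, DMF, 0 °C
Reagents that add atoms: tert-butyldimethylsilyl chloride, CC(C)(C)[Si](C)(C)Cl
Why: Silylation distinguishes the secondary from the tertiary hydroxyl on steric grounds and leaves the tertiary OH free for etherification.

Step 6
Reactants: 7 (2E)-pent-2-en-4-yn-1-ol
Product: 8 methyl (2E)-pent-2-en-4-yn-1-yl carbonate
Conditions: ClCO2Me, pyridine, CH2Cl2, 0 °C
Reagents that add atoms: methyl chloroformate, COC(=O)Cl
Why: Acylation of the primary allylic alcohol gives the carbonate leaving group needed for allyl–iridium formation.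

Step 7
Reactants: 8 methyl (2E)-pent-2-en-4-yn-1-yl carbonate
Product: 10 (2E)-4-bromopenta-2,4-dien-1-yl methyl carbonate, via alkenylborane 9 (not isolated)
Conditions: B-bromo-9-borabicyclo[3.3.1]nonane, CH2Cl2, 0 °C; then AcOH
Reagents that add atoms: B-bromo-9-borabicyclo[3.3.1]nonane, BrB1C2CCCC1CCC2
Why: Bromoboration adds B–Br syn across the terminal alkyne with bromine on the internal carbon, and protonolysis of the C–B bond leaves the 2-bromo-1,3-diene, a masked acrylate.

Step 8
Reactants: 6 (5S)-3-[(tert-butyldimethylsilyl)oxy]-5,9-dimethyldeca-1,8-dien-5-ol; 10 (2E)-4-bromopenta-2,4-dien-1-yl methyl carbonate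
Product: 11 {[(5S)-5-{[(3S)-2-bromopenta-1,4-dien-3-yl]oxy}-5,9-dimethyldeca-1,8-dien-3-yl]oxy}(tert-butyl)dimethylsilane
Conditions: 6, n-BuLi, THF, −78 °C; CuI; then 10, [Ir(cod)Cl]2 (2 mol %), binaphthol-derived N,N-bis(1-phenylethyl)phosphoramidite (4 mol %, the enantiomer giving the 3S ether), THF, rt
Reagents that add atoms: none
Why: Iridium-catalysed allylic etherification, in which the copper alkoxide attacks the substituted terminus of the allyl–iridium complex to give the branched ether, the new C5 centre being set by the ligand and not by the remote C10.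

Step 9
Reactants: 11 bromodiene ether
Product: 12 methyl (3S)-3-{[(5S)-3-[(tert-butyldimethylsilyl)oxy]-5,9-dimethyldeca-1,8-dien-5-yl]oxy}-2-methylidenepent-4-enoate
Conditions: Pd(PPh3)4 (5 mol %), CO (1 atm), MeOH, Et3N, DMF, 60 °C
Reagents that add atoms: carbon monoxide, [C-]#[O+]; methanol, CO
Why: Alkoxycarbonylation of the vinyl bromide (oxidative addition to zerovalent palladium, CO insertion, methanolysis) gives the 2-substituted acrylate without touching C5 or C10.

Step 10
Reactants: 12 silyl ether acrylate
Product: 13 methyl (3S)-3-{[(5S)-3-hydroxy-5,9-dimethyldeca-1,8-dien-5-yl]oxy}-2-methylidenepent-4-enoate (both carbinol epimers)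
Conditions: Bu4NF, AcOH, THF, rt
Reagents that add atoms: none
Why: Fluoride desilylation, buffered so that no alkoxide can add to the acrylate.

Step 11
Reactants: 13 allylic alcohol tetraene
Product: 14 methyl 2-[(2S,7S)-5-hydroxy-7-methyl-7-(4-methylpent-3-en-1-yl)-2,5,6,7-tetrahydrooxepin-2-yl]prop-2-enoate (both C5 epimers)
Conditions: RuCl2(PCy3)2(=CHPh) (first-generation Grubbs catalyst, 5 mol %), CH2Cl2 (0.005 M), 40 °C
Reagents that add atoms: none
Why: Ring-closing metathesis with the first-generation catalyst engages only the two monosubstituted vinyl groups (the acrylate and the trisubstituted alkene stay inert) and closes the oxepane ring with the cis C6=C7 bond.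

Step 12
Reactants: 14 oxepenol
Product: 15 methyl 2-[(2S,7S)-7-methyl-7-(4-methylpent-3-en-1-yl)-5-oxo-2,5,6,7-tetrahydrooxepin-2-yl]prop-2-enoate
Conditions: Dess–Martin periodinane, NaHCO3, CH2Cl2, 0 °C
Reagents that add atoms: none
Why: Buffered hypervalent-iodine oxidation converges both C8 epimers into one enone under neutral conditions that leave the γ-position C5 intact.

Step 13
Reactants: 15 oxepenone
Product: 16 methyl (1S,6S)-6-methyl-8-oxo-11-oxabicyclo[4.4.1]undeca-2,9-diene-2-carboxylate
Conditions: second-generation Hoveyda–Grubbs catalyst RuCl2(SIMes)(=CH-C6H4-2-OiPr) (10 mol %), toluene (0.002 M), 80 °C, Ar sparge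
Reagents that add atoms: none
Why: Second ring-closing metathesis, in which the catalyst loads onto the trisubstituted alkene (loss of 2-methylpropene) and closes onto the acrylate to give the C3=C4 enoate of the oxepine ring, possible because the two arms are cis across the ether oxygen.

Step 14
Reactants: 16 bicyclic dienone
Product: 17 methyl (1S,6S,8R)-8-hydroxy-6-methyl-11-oxabicyclo[4.4.1]undeca-2,9-diene-2-carboxylate
Conditions: NaBH4, CeCl3·7H2O, MeOH, −78 °C
Reagents that add atoms: none
Why: Luche 1,2-reduction, in which hydride should attack the C8 carbonyl from face Y (the outer face, away from the C1–C4 bridge) and so place the hydroxyl on face X.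

Step 15
Reactants: 17 bicyclic dienol; 18 mono-tert-butyl malonate
Product: 19 tert-butyl (1S,6S,8R)-2-(methoxycarbonyl)-6-methyl-11-oxabicyclo[4.4.1]undeca-2,9-dien-8-yl propanedioate
Conditions: DCC, DMAP (cat.), CH2Cl2, 0 °C to rt
Reagents that add atoms: none
Why: Steglich esterification attaches the malonyl tether to O8 with retention at C8.

Step 16
Reactants: 19 mixed malonate
Product: 20 2-[(2,2,6,6-tetramethylpiperidin-1-yl)oxy] derivative of 19 (either configuration at the malonyl carbon)
Conditions: NaH, THF, 0 °C; then CuCl2, TEMPO, rt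
Reagents that add atoms: TEMPO, CC1(C)CCCC(C)(C)N1[O]
Why: Oxidative α-aminoxylation, in which divalent copper oxidises the malonate enolate by one electron and the malonyl radical is captured by the nitroxide before it can cyclise at this temperature.

Step 17
Reactants: 20 malonyl alkoxyamine
Product: 21 tricyclic aminoxy lactone (5R,6S,7R,8R,10S): cis-fused γ-lactone O8–C(=O)–C11–C7–C8 on face X, CO2tBu on C11, O–N(2,2,6,6-tetramethylpiperidinyl) on C6 on face Y
Conditions: PhCl (0.01 M, degassed), 130 °C, sealed tube
Reagents that add atoms: none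
Why: On heating, the C11–O bond of the alkoxyamine homolyses reversibly (persistent-radical effect); whenever the malonyl radical is free in its s-cis ester rotamer it adds to C7 (forming C11–C7 and the temporary γ-lactone), and the secondary C6 radical so formed is captured irreversibly by the nitroxide (forming O–C6). The closest known reaction type is the thermal carboaminoxylation of unactivated alkenes by malonyl–TEMPO alkoxyamines, run here intramolecularly through an allylic ester tether as in radical lactone closures of allyl malonates. The only ring closed is the five-membered lactone, by 5-exo-trig attack (6-endo attack on C6 is disfavoured by the short tether); the C6–O bond is made without ring closure. C7 is controlled by the tether, because a five-membered ring across C7–C8 can only be cis-fused, so C11 enters on face X where O8 sits; C6 is controlled by the substrate, because face X of the planar C6 radical is shielded by the new lactone on C7 and by C4 on C5, so the bulky nitroxide binds on face Y, trans to C11 and cis to the bridging oxygen; C11 is of no consequence, as it becomes sp2 in step 18. The step needs cyclisation to outrun loss of the radical: the malonyl radical has no β-hydrogen and cannot disproportionate with the nitroxide, premature capture is reversible, dilution suppresses intermolecular addition, and the C3=C4 enoate is out of reach.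

Step 18
Reactants: 21 tricyclic aminoxy lactone
Product: 23 tert-butyl 2-substituted acrylate with free 8-OH and 6-O-aminoxy group (5R,6S,7R,8R,10S), via malonic half-acid 22 (not isolated)
Conditions: LiOH, THF/H2O, 0 °C; AcOH to pH 6; then aq. HCHO, Et2NH, 55 °C
Reagents that add atoms: formaldehyde, C=O
Why: Hydroxide opens the malonate-activated γ-lactone (the tert-butyl ester is inert and later cannot lactonise onto the free 8-OH), and Mannich condensation with decarboxylative elimination then expels the tether carbon as CO2 and installs C13 as the methylidene group.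

Step 19
Reactants: 24 (R)-lactic acid; 25 pivalaldehyde
Product: 26 (2R,5R)-2-tert-butyl-5-methyl-1,3-dioxolan-4-one
Conditions: TsOH (cat.), pentane, reflux, Dean–Stark; crystallisation
Reagents that add atoms: none
Why: Acetalisation gives mainly the cis-dioxolanone, whose tert-butyl-bearing acetal carbon stores the chirality while C5 is made planar in the next step.

Step 20
Reactants: 26 dioxolanone; 27 phenyl vinyl sulfoxide
Product: 28 (2R,5S)-2-tert-butyl-5-methyl-5-[2-(phenylsulfinyl)ethyl]-1,3-dioxolan-4-one (both sulfoxide epimers)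
Conditions: LiN(iPr)2, THF, −78 °C; then 27; AcOH quench
Reagents that add atoms: none
Why: Michael addition of the lithium enolate to the vinyl sulfoxide occurs on the face opposite the tert-butyl group (self-regeneration of the stereocentre) and sets the quaternary carbon.

Step 21
Reactants: 28 sulfoxide
Product: 29 (2R,5S)-2-tert-butyl-5-ethenyl-5-methyl-1,3-dioxolan-4-one
Conditions: toluene, NaHCO3, 110 °C
Reagents that add atoms: none
Why: Thermal syn-elimination of the sulfoxide can only take a hydrogen from the CH2 next to the quaternary carbon and unveils the vinyl group.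

Step 22
Reactants: 29 vinyl dioxolanone
Product: 30 (2S)-2-hydroxy-2-methylbut-3-enoic acid
Conditions: 2 M HCl, THF, 40 °C
Reagents that add atoms: none
Why: Acid hydrolysis of the acylal at the acetal carbon releases the hydroxy acid with its quaternary centre unchanged, both ring oxygens staying in the acid.

Step 23
Reactants: 30 (2S)-2-hydroxy-2-methylbut-3-enoic acid
Product: 32 (2S)-2-methyl-2-[(triethylsilyl)oxy]but-3-enoic acid, via bis-silyl derivative 31 (not isolated)
Conditions: Et3SiOTf (2.2 equiv), 2,6-lutidine, CH2Cl2, 0 °C; then MeOH/H2O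
Reagents that add atoms: triethylsilyl triflate, CC[Si](CC)(CC)OS(=O)(=O)C(F)(F)F
Why: Silyl triflate caps the hindered tertiary hydroxyl and the acid, and the labile silyl ester is solvolysed selectively.

Step 24
Reactants: 23 tert-butyl acrylate alcohol; 32 silyl-protected acid
Product: 34 8-O-[(2S)-2-methyl-2-(triethylsilyloxy)but-3-enoyl] ester of 23, via mixed anhydride 33 (not isolated)
Conditions: 32, 2,4,6-trichlorobenzoyl chloride, Et3N, toluene, rt; then 23, DMAP, rt
Reagents that add atoms: none
Why: Yamaguchi esterification acylates the only free hydroxyl (O8) with retention at C8 while O6 is still masked as the alkoxyamine, which rules out lactonisation or acylation at the wrong oxygen.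

Step 25
Reactants: 34 fully protected ester
Product: 35 6-hydroxy compound (34 with C6–OH in place of the C6–O–N group)
Conditions: Zn dust, AcOH/THF/H2O, 50 °C
Reagents that add atoms: none
Why: Reductive N–O cleavage by zinc frees the C6 hydroxyl with retention, the C6–O bond made in step 17 staying intact and the tert-butyl ester resisting lactonisation under these conditions.

Step 26
Reactants: 35 6-hydroxy compound
Product: 36 target, (5R,6S,7R,8R,10S) core with (S)-2-hydroxy-2-methylbut-3-enoate on O8
Conditions: CF3CO2H/CH2Cl2 (1:5), 0 °C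
Reagents that add atoms: none
Why: Acidolysis cleaves the tert-butyl ester and the silyl ether, and the liberated acrylic acid closes on the only free hydroxyl (O6) to give the trans-fused α-methylene γ-lactone without touching a stereocentre.

## Compound list

1 | geraniol | CC(C)=CCC/C(C)=C/CO | starting material
2 | (2S,3S)-2,3-epoxygeraniol | OC[C@@H]1O[C@@]1(C)CCC=C(C)C | intermediate
3 | (3S)-3,7-dimethyloct-6-ene-1,3-diol | OCC[C@@](C)(O)CCC=C(C)C | intermediate
4 | (3S)-3-hydroxy-3,7-dimethyloct-6-enal | O=CC[C@@](C)(O)CCC=C(C)C | intermediate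
5 | (5S)-5,9-dimethyldeca-1,8-diene-3,5-diol, both C3 epimers | C=CC(O)C[C@@](C)(O)CCC=C(C)C | intermediate
6 | (5S)-3-[(tert-butyldimethylsilyl)oxy]-5,9-dimethyldeca-1,8-dien-5-ol, both C3 epimers | C=CC(O[Si](C)(C)C(C)(C)C)C[C@@](C)(O)CCC=C(C)C | intermediate
7 | (2E)-pent-2-en-4-yn-1-ol | C#C/C=C/CO | starting material
8 | methyl (2E)-pent-2-en-4-yn-1-yl carbonate | C#C/C=C/COC(=O)OC | intermediate
9 | (2E,4Z)-5-(9-borabicyclo[3.3.1]nonan-9-yl)-4-bromopenta-2,4-dien-1-yl methyl carbonate | COC(=O)OC/C=C/C(Br)=C/B1C2CCCC1CCC2 | intermediate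
10 | (2E)-4-bromopenta-2,4-dien-1-yl methyl carbonate | COC(=O)OC/C=C/C(Br)=C | intermediate
11 | {[(5S)-5-{[(3S)-2-bromopenta-1,4-dien-3-yl]oxy}-5,9-dimethyldeca-1,8-dien-3-yl]oxy}(tert-butyl)dimethylsilane, both silyloxy-carbon epimers | C=CC(O[Si](C)(C)C(C)(C)C)C[C@](C)(CCC=C(C)C)O[C@@H](C=C)C(Br)=C | intermediate
12 | methyl (3S)-3-{[(5S)-3-[(tert-butyldimethylsilyl)oxy]-5,9-dimethyldeca-1,8-dien-5-yl]oxy}-2-methylidenepent-4-enoate | C=CC(O[Si](C)(C)C(C)(C)C)C[C@](C)(CCC=C(C)C)O[C@@H](C=C)C(=C)C(=O)OC | intermediate
13 | methyl (3S)-3-{[(5S)-3-hydroxy-5,9-dimethyldeca-1,8-dien-5-yl]oxy}-2-methylidenepent-4-enoate, both carbinol epimers | C=CC(O)C[C@](C)(CCC=C(C)C)O[C@@H](C=C)C(=C)C(=O)OC | intermediate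
14 | methyl 2-[(2S,7S)-5-hydroxy-7-methyl-7-(4-methylpent-3-en-1-yl)-2,5,6,7-tetrahydrooxepin-2-yl]prop-2-enoate, both C5 epimers | OC1C=C[C@@H](C(=C)C(=O)OC)O[C@@](C)(CCC=C(C)C)C1 | intermediate
15 | methyl 2-[(2S,7S)-7-methyl-7-(4-methylpent-3-en-1-yl)-5-oxo-2,5,6,7-tetrahydrooxepin-2-yl]prop-2-enoate | O=C1C=C[C@@H](C(=C)C(=O)OC)O[C@@](C)(CCC=C(C)C)C1 | intermediate
16 | methyl (1S,6S)-6-methyl-8-oxo-11-oxabicyclo[4.4.1]undeca-2,9-diene-2-carboxylate | O=C1C[C@]2(C)CCC=C(C(=O)OC)[C@@H](O2)C=C1 | intermediate
17 | methyl (1S,6S,8R)-8-hydroxy-6-methyl-11-oxabicyclo[4.4.1]undeca-2,9-diene-2-carboxylate | O[C@@H]1C[C@]2(C)CCC=C(C(=O)OC)[C@@H](O2)C=C1 | intermediate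
18 | mono-tert-butyl malonate (3-tert-butoxy-3-oxopropanoic acid) | CC(C)(C)OC(=O)CC(=O)O | starting material
19 | tert-butyl (1S,6S,8R)-2-(methoxycarbonyl)-6-methyl-11-oxabicyclo[4.4.1]undeca-2,9-dien-8-yl propanedioate | CC(C)(C)OC(=O)CC(=O)O[C@@H]1C[C@]2(C)CCC=C(C(=O)OC)[C@@H](O2)C=C1 | intermediate
20 | 2-[(2,2,6,6-tetramethylpiperidin-1-yl)oxy] derivative of 19, malonyl carbon unspecified | CC(C)(C)OC(=O)C(ON1C(C)(C)CCCC1(C)C)C(=O)O[C@@H]2C[C@]3(C)CCC=C(C(=O)OC)[C@@H](O3)C=C2 | intermediate
21 | tricyclic aminoxy lactone (5R,6S,7R,8R,10S), γ-lactone on C7–C8, CO2tBu on C11 (unspecified), aminoxy group on C6 | CC(C)(C)OC(=O)C1C(=O)O[C@@H]2C[C@]3(C)CCC=C(C(=O)OC)[C@@H](O3)[C@@H](ON4C(C)(C)CCCC4(C)C)[C@@H]21 | intermediate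
22 | malonic half-acid (lactone of 21 opened, 8-OH free) | O[C@@H]1C[C@]2(C)CCC=C(C(=O)OC)[C@@H](O2)[C@@H](ON3C(C)(C)CCCC3(C)C)[C@@H]1C(C(=O)O)C(=O)OC(C)(C)C | intermediate
23 | tert-butyl acrylate with 8-OH and 6-O-aminoxy group (5R,6S,7R,8R,10S) | O[C@@H]1C[C@]2(C)CCC=C(C(=O)OC)[C@@H](O2)[C@@H](ON3C(C)(C)CCCC3(C)C)[C@@H]1C(=C)C(=O)OC(C)(C)C | intermediate
24 | (R)-lactic acid | C[C@@H](O)C(=O)O | starting material
25 | pivalaldehyde | CC(C)(C)C=O | starting material
26 | (2R,5R)-2-tert-butyl-5-methyl-1,3-dioxolan-4-one | C[C@H]1O[C@@H](C(C)(C)C)OC1=O | intermediate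
27 | phenyl vinyl sulfoxide | C=CS(=O)c1ccccc1 | starting material
28 | (2R,5S)-2-tert-butyl-5-methyl-5-[2-(phenylsulfinyl)ethyl]-1,3-dioxolan-4-one, sulfur unspecified | C[C@@]1(CCS(=O)c2ccccc2)O[C@@H](C(C)(C)C)OC1=O | intermediate
29 | (2R,5S)-2-tert-butyl-5-ethenyl-5-methyl-1,3-dioxolan-4-one | C[C@@]1(C=C)O[C@@H](C(C)(C)C)OC1=O | intermediate
30 | (2S)-2-hydroxy-2-methylbut-3-enoic acid | C=C[C@](C)(O)C(=O)O | intermediate
31 | triethylsilyl (2S)-2-methyl-2-[(triethylsilyl)oxy]but-3-enoate | C=C[C@](C)(O[Si](CC)(CC)CC)C(=O)O[Si](CC)(CC)CC | intermediate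
32 | (2S)-2-methyl-2-[(triethylsilyl)oxy]but-3-enoic acid | C=C[C@](C)(O[Si](CC)(CC)CC)C(=O)O | intermediate
33 | mixed anhydride of 32 with 2,4,6-trichlorobenzoic acid | C=C[C@](C)(O[Si](CC)(CC)CC)C(=O)OC(=O)c1c(Cl)cc(Cl)cc1Cl | intermediate
34 | 8-O-[(2S)-2-methyl-2-(triethylsilyloxy)but-3-enoyl] ester of 23 | C=C[C@](C)(O[Si](CC)(CC)CC)C(=O)O[C@@H]1C[C@]2(C)CCC=C(C(=O)OC)[C@@H](O2)[C@@H](ON3C(C)(C)CCCC3(C)C)[C@@H]1C(=C)C(=O)OC(C)(C)C | intermediate
35 | 6-hydroxy compound (34 with C6–OH) | C=C[C@](C)(O[Si](CC)(CC)CC)C(=O)O[C@@H]1C[C@]2(C)CCC=C(C(=O)OC)[C@@H](O2)[C@@H](O)[C@@H]1C(=C)C(=O)OC(C)(C)C | intermediate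
36 | target CNP0325750.1 | C=C[C@](C)(O)C(=O)O[C@@H]1C[C@]2(C)CCC=C(C(=O)OC)[C@@H](O2)[C@H]2OC(=O)C(=C)[C@@H]21 | target

## Step count and risks

Total step count: 26. Longest linear sequence: 19 (steps 1–5, 8–18, 24–26).

Three steps most likely to fail:

1. Step 17. Ring closure has to pass through the minor s-cis ester rotamer; if it is too slow at a temperature the alkoxyamine tolerates, repeated homolysis would drain the malonyl radical by hydrogen abstraction, or capture at C6 could lose its facial preference. The fallback would set out from 19 and come back at 21, making the two bonds in separate operations. Bromination (DBU, CBr4, THF, −78 °C) would give the bromomalonate F1. Copper-catalysed atom-transfer radical cyclisation (CuBr, tris(2-pyridylmethyl)amine, 1,2-dichloroethane, 80 °C), a chain process that tolerates a slow closure, would give the cyclised secondary bromide F2. Exchange of bromine for the nitroxide at C6 (Cu powder, Cu(OTf)2 cat., 4,4′-di-tert-butyl-2,2′-bipyridine, TEMPO, benzene, 70 °C) would then give 21, the planar C6 radical being captured on face Y as in the main route.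

2. Step 8. The hindered tertiary copper alkoxide may attack the allyl–iridium intermediate too slowly, so that carbonate decomposition or attack at the unsubstituted terminus takes over, or the catalyst may fail to set C5 cleanly. The fallback would set out from 6 and come back at 11, giving up catalyst control for separation of C5 epimers. Acid-catalysed addition of 6 to methoxyallene (PPTS, CH2Cl2, 0 °C) would give the mixed acrolein acetal F3. Lewis-acid substitution of the methoxy group by an alkynylstannane (trimethyl[(tributylstannyl)ethynyl]silane, BF3·OEt2, CH2Cl2, −78 °C) would give the silylalkyne ether F4 as both C5 epimers. Desilylation (K2CO3, MeOH) and chromatography would give the (3S) terminal alkyne F5. Bromoboration (B-bromo-9-borabicyclo[3.3.1]nonane; then AcOH) through the alkenylborane F6 would give 11.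

3. Step 13. The trisubstituted alkene may load the ruthenium carbene too slowly, so that the catalyst decomposes or oligomers form before the bridged ring closes. The fallback would set out from 15 and come back at 16. Ozonolysis selective for the electron-rich trisubstituted alkene (O3, CH2Cl2/pyridine, −78 °C; Me2S) would give the aldehyde F7. Aldehyde-selective Wittig methylenation (Ph3P=CH2, THF, −78 °C) would give the terminal alkene F8. Ring-closing metathesis of this monosubstituted alkene with the acrylate (same second-generation catalyst, toluene, 60 °C) would give 16.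

Further compounds
F1 | step 17 | tert-butyl bromomalonate ester of 17 (2-bromo derivative of 19) | CC(C)(C)OC(=O)C(Br)C(=O)O[C@@H]1C[C@]2(C)CCC=C(C(=O)OC)[C@@H](O2)C=C1
F2 | step 17 | cyclised bromide (21 with Br on C6 in place of the aminoxy group, C6 unspecified) | CC(C)(C)OC(=O)C1C(=O)O[C@@H]2C[C@]3(C)CCC=C(C(=O)OC)[C@@H](O3)C(Br)[C@@H]21
F3 | step 8 | mixed acrolein acetal of 6, (5S)-5-[(1-methoxyprop-2-en-1-yl)oxy] silyl ether | C=CC(O[Si](C)(C)C(C)(C)C)C[C@](C)(CCC=C(C)C)OC(OC)C=C
F4 | step 8 | 5-(trimethylsilyl)pent-1-en-4-yn-3-yl ether of 6, both epimers at the new centre | C=CC(O[Si](C)(C)C(C)(C)C)C[C@](C)(CCC=C(C)C)OC(C=C)C#C[Si](C)(C)C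
F5 | step 8 | (3S)-pent-1-en-4-yn-3-yl ether of 6 | C=CC(O[Si](C)(C)C(C)(C)C)C[C@](C)(CCC=C(C)C)O[C@@H](C=C)C#C
F6 | step 8 | alkenylborane from bromoboration of F5 | C=CC(O[Si](C)(C)C(C)(C)C)C[C@](C)(CCC=C(C)C)O[C@@H](C=C)/C(Br)=C/B1C2CCCC1CCC2
F7 | step 13 | aldehyde from ozonolysis of 15, methyl 2-[(2S,7S)-7-methyl-5-oxo-7-(3-oxopropyl)-2,5,6,7-tetrahydrooxepin-2-yl]prop-2-enoate | O=C1C=C[C@@H](C(=C)C(=O)OC)O[C@@](C)(CCC=O)C1
F8 | step 13 | terminal alkene, methyl 2-[(2S,7S)-7-(but-3-en-1-yl)-7-methyl-5-oxo-2,5,6,7-tetrahydrooxepin-2-yl]prop-2-enoate | O=C1C=C[C@@H](C(=C)C(=O)OC)O[C@@](C)(CCC=C)C1
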